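**Plan**
- Retrosynthetic cuts: the O–Si bond; in ring C the C4–C4a bond (Friedel–Crafts acylation) and the O1–C2 bond (Mitsunobu etherification); in ring A the C8–C8a, C6–C7 and C4a–C8a bonds (cyclobutenone/ynol ether benzannulation); in the side chain the CH2–alkyne bond (epoxide opening).
- Forward order: the chiral methoxyalkyne is assembled from methacrolein, ring A is then built around it, ring C is closed by etherification followed by acylation, and the silyl group is removed last.
- Enabling feature (flavanone numbering): ring A is a 1,3,5-trioxygenated benzene (O1 on C8a, OMe on C5 and C7) with the carbon chain on C8 between C8a–O and C7–OMe and hydrogen on C6 and, before ring C exists, on C4a. A 3-methoxyvinylketene and a methoxyalkyne deliver exactly this pattern with mechanistically fixed regiochemistry.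
- Stereochemistry: the side-chain carbinol comes from a hydrolytic kinetic resolution of the terminal epoxide (catalyst control); C2 comes from ethyl (R)-3-hydroxy-3-phenylpropanoate with Mitsunobu inversion to 2S.

Key step: step 6

Remark: the side-chain carbinol keeps its spatial arrangement from the epoxide onward; its descriptor changes from R to S only because the CIP ranking of its neighbours changes when the epoxide is opened.

**Route**

Step 1
Reactants: 1 methacrolein
Product: 2 rac-2-(prop-1-en-2-yl)oxirane
Conditions: NaH, DMSO/THF; Me3S+ I−, −5 °C; then 1, −5 °C → rt; fractional distillation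
Reagents that add atoms: trimethylsulfonium iodide, C[S+](C)C.[I-]
Why: Corey–Chaykovsky epoxidation; the unstabilised sulfonium ylide adds irreversibly to the carbonyl group of the enal (1,2 and not 1,4) and the betaine closes to the vinyl epoxide, racemic at this stage.

Step 2
Reactants: 2 rac-2-(prop-1-en-2-yl)oxirane
Product: 3 (R)-2-(prop-1-en-2-yl)oxirane
Conditions: (R,R)-(salen)Co(OAc) (0.5–1 mol %; salen = N,N'-bis(3,5-di-tert-butylsalicylidene)cyclohexane-1,2-diaminate), H2O (0.55 equiv), 0 °C → rt; distillation from the diol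
Reagents that add atoms: none
Why: Hydrolytic kinetic resolution of a terminal epoxide; the (R,R)-catalyst should hydrolyse the (S)-epoxide and leave the (R)-epoxide, which is how the side-chain stereocentre is set (catalyst control), and the volatile epoxide is separated from the diol by distillation.

Step 3
Reactants: 4 chloroacetaldehyde dimethyl acetal; 3 (R)-2-(prop-1-en-2-yl)oxirane
Product: 6 (3S)-6-methoxy-2-methylhex-1-en-5-yn-3-ol, via sodium methoxyacetylide 5 (not isolated)
Conditions: NaNH2 (3 equiv per 4), liq. NH3, −40 °C; then 3, THF co-solvent, −33 °C; solid NH4Cl, evaporation of NH3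
Reagents that add atoms: none
Why: Two eliminations from the chloroacetal give the alkoxyacetylide (the classical access to alkoxyacetylenes), which opens the terminal epoxide by SN2 attack at the unhindered CH2 (acetylide opening of an epoxide in liquid ammonia); without a Lewis acid the allylic carbon and the SN2' terminus should stay untouched, and the stereocentre is not involved.

Step 4
Reactants: 6 (3S)-6-methoxy-2-methylhex-1-en-5-yn-3-ol
Product: 7 (3S)-6-methoxy-2-methyl-3-(triisopropylsilyloxy)hex-1-en-5-yne
Conditions: TIPSOTf, 2,6-lutidine, CH2Cl2, −78 → −20 °C; NaHCO3 work-up; Et3N-deactivated silica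
Reagents that add atoms: triisopropylsilyl trifluoromethanesulfonate, CC(C)[Si](OS(=O)(=O)C(F)(F)F)(C(C)C)C(C)C
Why: Silylation of a secondary alcohol with a silyl triflate and a hindered base; the always-basic medium protects the acid-labile ynol ether and prevents the hydroxyl from cyclising onto it.

Step 5
Reactants: 8 3-ethoxycyclobut-2-en-1-one
Product: 9 3-methoxycyclobut-2-en-1-one
Conditions: MeOH (solvent), p-TsOH·H2O (cat.), rt; solid NaHCO3, evaporation, one repeat cycle; distillation
Reagents that add atoms: methanol, CO
Why: Acid-catalysed addition–elimination at C3 of a vinylogous ester (vinylogous transesterification), driven by the large excess of methanol; at room temperature the four-membered ring does not open.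

Step 6
Reactants: 9 3-methoxycyclobut-2-en-1-one; 7 (3S)-6-methoxy-2-methyl-3-(triisopropylsilyloxy)hex-1-en-5-yne
Product: 14 2-[(2S)-3-methyl-2-(triisopropylsilyloxy)but-3-enyl]-3,5-dimethoxyphenol, via 3-methoxyvinylketene 10 (not isolated), via vinylcyclobutenone adduct 11 (not isolated), via dienylketene 12 (not isolated), via cyclohexadienone tautomer 13 (not isolated)
Conditions: 9 (1.5 equiv), toluene, sealed tube, 80 °C then 110 °C; then K2CO3, MeOH, rt (returns any O-acylated phenol)
Reagents that add atoms: none
Why: Heat opens 9 by 4π electrocyclic ring opening to the vinylketene 10, and the nucleophilic alkyne carbon of 7 (the one carrying the side chain) attacks the ketene carbonyl carbon in a [2+2] cycloaddition that forms C8–C8a and C6–C7 and gives the vinylcyclobutenone 11. A second 4π opening gives the dienylketene 12, whose thermally allowed disrotatory 6π electrocyclisation joins C4a to C8a and closes ring A as the cyclohexadienone 13, which tautomerises to the phenol 14. The closest known reaction type is the Danheiser benzannulation of cyclobutenones with alkoxy- and siloxyalkynes, applied here to a 3-alkoxycyclobutenone so that a phloroglucinol diether results. No stereocentre is created (the sp3 ring carbon of 11 is lost on ring opening) and the silyloxy-bearing carbon is a spectator under neutral thermal conditions. The selectivity needed is the orientation of the [2+2] step, which the polarisation of the ynol ether secures by placing the side chain ortho and the alkyne methoxy group meta to the new hydroxyl; the same polarisation makes the alkyne react in preference to the unactivated isopropenyl group, and a methyl ynol ether has no β-hydrogen for retro-ene loss of ketene at this temperature.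

Step 7
Reactants: 14 2-[(2S)-3-methyl-2-(triisopropylsilyloxy)but-3-enyl]-3,5-dimethoxyphenol; 15 ethyl (R)-3-hydroxy-3-phenylpropanoate
Product: 16 ethyl (3S)-3-{3,5-dimethoxy-2-[(2S)-3-methyl-2-(triisopropylsilyloxy)but-3-enyl]phenoxy}-3-phenylpropanoate
Conditions: PPh3, DIAD, toluene/THF, 0 °C → rt
Reagents that add atoms: none
Why: Mitsunobu etherification; the phenoxide displaces the oxyphosphonium of the secondary benzylic alcohol by SN2 with inversion, so the R alcohol sets the future C2 as S, and the phenol has one free ortho position and sufficient acidity.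

Step 8
Reactants: 16 ethyl (3S)-3-{3,5-dimethoxy-2-[(2S)-3-methyl-2-(triisopropylsilyloxy)but-3-enyl]phenoxy}-3-phenylpropanoate
Product: 17 (3S)-3-{3,5-dimethoxy-2-[(2S)-3-methyl-2-(triisopropylsilyloxy)but-3-enyl]phenoxy}-3-phenylpropanoic acid
Conditions: LiOH·H2O, THF/H2O, 0 °C → rt; cold dilute HCl to pH 4
Reagents that add atoms: lithium hydroxide (supplies the carboxylate oxygen), [Li+].[OH-]
Why: Saponification; hydroxide attack at the ester carbonyl at 0 °C should outrun α-deprotonation and β-elimination of the aryloxide, and the silyl ether, alkene and aryl ethers are inert.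

Step 9
Reactants: 17 (3S)-3-{3,5-dimethoxy-2-[(2S)-3-methyl-2-(triisopropylsilyloxy)but-3-enyl]phenoxy}-3-phenylpropanoic acid
Product: 19 (2S)-5,7-dimethoxy-8-[(2S)-3-methyl-2-(triisopropylsilyloxy)but-3-enyl]-2-phenylchroman-4-one, via acid chloride 18 (not isolated)
Conditions: 1-chloro-N,N,2-trimethylprop-1-en-1-amine, CH2Cl2, 0 °C; then 2,6-di-tert-butylpyridine, SnCl4, −78 °C; NaHCO3 quench at −78 °C
Reagents that add atoms: none
Why: Intramolecular Friedel–Crafts acylation; the acid chloride is made under neutral conditions and the acylium closes the six-membered ring C at C4a, the only free position ortho to the ether oxygen and doubly activated by the C5 and C7 methoxy groups, at a temperature where the hindered pyridine traps HCl and the benzylic C2–O bond, silyl ether and alkene should survive.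

Step 10
Reactants: 19 (2S)-5,7-dimethoxy-8-[(2S)-3-methyl-2-(triisopropylsilyloxy)but-3-enyl]-2-phenylchroman-4-one
Product: 20 (2S)-8-[(2S)-2-hydroxy-3-methylbut-3-enyl]-5,7-dimethoxy-2-phenylchroman-4-one (CNP0171002.1)
Conditions: HF·pyridine, pyridine, THF, 0 °C → rt
Reagents that add atoms: none
Why: Fluoride-driven Si–O cleavage under buffered, weakly acidic conditions, which avoid the base-induced opening of the flavanone to the chalcone that would scramble C2.

**Compound list**

1 | methacrolein | CC(=C)C=O | starting material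
2 | rac-2-(prop-1-en-2-yl)oxirane | C=C(C)C1CO1 | intermediate
3 | (R)-2-(prop-1-en-2-yl)oxirane | C=C(C)[C@@H]1CO1 | intermediate
4 | chloroacetaldehyde dimethyl acetal | COC(CCl)OC | starting material
5 | sodium methoxyacetylide | [Na+].[C-]#COC | intermediate
6 | (3S)-6-methoxy-2-methylhex-1-en-5-yn-3-ol | C=C(C)[C@@H](O)CC#COC | intermediate
7 | (3S)-6-methoxy-2-methyl-3-(triisopropylsilyloxy)hex-1-en-5-yne | C=C(C)[C@@H](O[Si](C(C)C)(C(C)C)C(C)C)CC#COC | intermediate
8 | 3-ethoxycyclobut-2-en-1-one | CCOC1=CC(=O)C1 | starting material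
9 | 3-methoxycyclobut-2-en-1-one | COC1=CC(=O)C1 | intermediate
10 | 3-methoxybuta-1,3-dien-1-one (3-methoxyvinylketene) | C=C(OC)C=C=O | intermediate
11 | 3-methoxy-4-(1-methoxyethenyl)-2-[(2S)-3-methyl-2-(triisopropylsilyloxy)but-3-enyl]cyclobut-2-en-1-one (both C4 epimers) | C=C(C)[C@@H](O[Si](C(C)C)(C(C)C)C(C)C)CC1=C(OC)C(C(=C)OC)C1=O | intermediate
12 | (3E)-3,5-dimethoxy-2-[(2S)-3-methyl-2-(triisopropylsilyloxy)but-3-enyl]hexa-1,3,5-trien-1-one | C=C(C)[C@@H](O[Si](C(C)C)(C(C)C)C(C)C)CC(=C=O)/C(OC)=C\C(OC)=C | intermediate
13 | 3,5-dimethoxy-2-[(2S)-3-methyl-2-(triisopropylsilyloxy)but-3-enyl]cyclohexa-2,4-dien-1-one | C=C(C)[C@@H](O[Si](C(C)C)(C(C)C)C(C)C)CC1=C(OC)C=C(OC)CC1=O | intermediate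
14 | 2-[(2S)-3-methyl-2-(triisopropylsilyloxy)but-3-enyl]-3,5-dimethoxyphenol | C=C(C)[C@@H](O[Si](C(C)C)(C(C)C)C(C)C)Cc1c(OC)cc(OC)cc1O | intermediate
15 | ethyl (R)-3-hydroxy-3-phenylpropanoate | CCOC(=O)C[C@@H](O)c1ccccc1 | starting material
16 | ethyl (3S)-3-{3,5-dimethoxy-2-[(2S)-3-methyl-2-(triisopropylsilyloxy)but-3-enyl]phenoxy}-3-phenylpropanoate | C=C(C)[C@@H](O[Si](C(C)C)(C(C)C)C(C)C)Cc1c(OC)cc(OC)cc1O[C@@H](CC(=O)OCC)c1ccccc1 | intermediate
17 | (3S)-3-{3,5-dimethoxy-2-[(2S)-3-methyl-2-(triisopropylsilyloxy)but-3-enyl]phenoxy}-3-phenylpropanoic acid | C=C(C)[C@@H](O[Si](C(C)C)(C(C)C)C(C)C)Cc1c(OC)cc(OC)cc1O[C@@H](CC(=O)O)c1ccccc1 | intermediate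
18 | (3S)-3-{3,5-dimethoxy-2-[(2S)-3-methyl-2-(triisopropylsilyloxy)but-3-enyl]phenoxy}-3-phenylpropanoyl chloride | C=C(C)[C@@H](O[Si](C(C)C)(C(C)C)C(C)C)Cc1c(OC)cc(OC)cc1O[C@@H](CC(=O)Cl)c1ccccc1 | intermediate
19 | (2S)-5,7-dimethoxy-8-[(2S)-3-methyl-2-(triisopropylsilyloxy)but-3-enyl]-2-phenylchroman-4-one | C=C(C)[C@@H](O[Si](C(C)C)(C(C)C)C(C)C)Cc1c(OC)cc(OC)c2c1O[C@H](c1ccccc1)CC2=O | intermediate
20 | (2S)-8-[(2S)-2-hydroxy-3-methylbut-3-enyl]-5,7-dimethoxy-2-phenylchroman-4-one | C=C(C)[C@@H](O)Cc1c(OC)cc(OC)c2c1O[C@H](c1ccccc1)CC2=O | target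

**Step count**

Total: 10 steps. Longest linear sequence: 9 steps (steps 1–4 and 6–10, from methacrolein); step 5 is a one-step side branch.

**Steps most likely to fail, with fallbacks**

Step 6. Opening of the donor-substituted cyclobutenone may need a temperature at which the vinylketene is consumed by self-condensation or by acylation of the product faster than the ynol ether traps it, so that 7 is left over or degraded. The fallback makes the same ketene at 0 °C from an acid chloride instead of a four-membered ring. It sets out from 7. Commercial methyl (E)-3-methoxybut-2-enoate is saponified with LiOH to (E)-3-methoxybut-2-enoic acid F1 and converted with oxalyl chloride and catalytic DMF into (E)-3-methoxybut-2-enoyl chloride F2. Slow addition of F2 to 7 and Et3N in CH2Cl2 at 0 °C should give 10 by 1,4-dehydrochlorination, the classical entry to vinylketenes, which is captured as 11 at low temperature. After filtration, brief warming in toluene at 80 °C takes 11 through 12 and 13 to 14, where the route is rejoined.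

Step 3. The opening in liquid ammonia may be slow enough that ammonolysis of the epoxide competes, or the acetylide may attack the allylic carbon or the alkene terminus of the vinyl epoxide. The fallback replaces the epoxide by a primary triflate that can only react at CH2. It sets out from 2. Resolution with the enantiomeric (S,S)-(salen)Co(OAc) and 0.45 equiv of water is run for the diol and gives (R)-3-methylbut-3-ene-1,2-diol F3. One-pot treatment with Tf2O and 2,6-lutidine at −78 °C, then TIPSOTf, gives (2R)-3-methyl-2-(triisopropylsilyloxy)but-3-enyl trifluoromethanesulfonate F4. The ammonia suspension of 5 is quenched with NH4Cl and the low-boiling methoxyacetylene F5 is distilled into cold THF. It is deprotonated with n-BuLi to amine-free lithium methoxyacetylide F6, which is alkylated with F4 in THF/DMPU at −78 → −20 °C. This gives 7 directly, so 6 is bypassed and the route is rejoined at 7.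

Step 9. Lewis-acid ionisation of the benzylic C2–O bond may erode the configuration at C2 before the ring closes, and hydrogen chloride may add to the isopropenyl group or strip the silyl group. The fallback builds ring C without an acylium ion and sets C2 by catalyst control; it replaces steps 7–9, sets out from 14 and returns at 19.
- Ortho-formylation (MgCl2, Et3N, paraformaldehyde, MeCN, reflux) at the only free ortho position gives 2-hydroxy-4,6-dimethoxy-3-[(2S)-3-methyl-2-(triisopropylsilyloxy)but-3-enyl]benzaldehyde F7.
- Excess ethynylmagnesium bromide in THF at 0 °C gives 1-{2-hydroxy-4,6-dimethoxy-3-[(2S)-3-methyl-2-(triisopropylsilyloxy)but-3-enyl]phenyl}prop-2-yn-1-ol F8.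
- MnO2 in CH2Cl2 gives 1-{2-hydroxy-4,6-dimethoxy-3-[(2S)-3-methyl-2-(triisopropylsilyloxy)but-3-enyl]phenyl}prop-2-yn-1-one F9.
- Et2NH in EtOH closes F9 by conjugate addition and 6-endo cyclisation to 5,7-dimethoxy-8-[(2S)-3-methyl-2-(triisopropylsilyloxy)but-3-enyl]-4H-chromen-4-one F10.
- Rhodium-catalysed asymmetric 1,4-addition of phenylboronic acid ([Rh(OH)(cod)]2 with an electron-poor atropisomeric bisphosphine, the enantiomer that gives 2S, in aqueous toluene at 50 °C) gives 19.

**Further compounds**

F1 | step 6 | (E)-3-methoxybut-2-enoic acid | CO/C(C)=C/C(=O)O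
F2 | step 6 | (E)-3-methoxybut-2-enoyl chloride | CO/C(C)=C/C(=O)Cl
F3 | step 3 | (R)-3-methylbut-3-ene-1,2-diol | C=C(C)[C@@H](O)CO
F4 | step 3 | (2R)-3-methyl-2-(triisopropylsilyloxy)but-3-enyl trifluoromethanesulfonate | C=C(C)[C@@H](O[Si](C(C)C)(C(C)C)C(C)C)COS(=O)(=O)C(F)(F)F
F5 | step 3 | methoxyacetylene | C#COC
F6 | step 3 | lithium methoxyacetylide | [Li]C#COC
F7 | step 9 | 2-hydroxy-4,6-dimethoxy-3-[(2S)-3-methyl-2-(triisopropylsilyloxy)but-3-enyl]benzaldehyde | C=C(C)[C@@H](O[Si](C(C)C)(C(C)C)C(C)C)Cc1c(OC)cc(OC)c(C=O)c1O
F8 | step 9 | 1-{2-hydroxy-4,6-dimethoxy-3-[(2S)-3-methyl-2-(triisopropylsilyloxy)but-3-enyl]phenyl}prop-2-yn-1-ol (both carbinol epimers) | C=C(C)[C@@H](O[Si](C(C)C)(C(C)C)C(C)C)Cc1c(OC)cc(OC)c(C(O)C#C)c1O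
F9 | step 9 | 1-{2-hydroxy-4,6-dimethoxy-3-[(2S)-3-methyl-2-(triisopropylsilyloxy)but-3-enyl]phenyl}prop-2-yn-1-one | C=C(C)[C@@H](O[Si](C(C)C)(C(C)C)C(C)C)Cc1c(OC)cc(OC)c(C(=O)C#C)c1O
F10 | step 9 | 5,7-dimethoxy-8-[(2S)-3-methyl-2-(triisopropylsilyloxy)but-3-enyl]-4H-chromen-4-one | C=C(C)[C@@H](O[Si](C(C)C)(C(C)C)C(C)C)Cc1c(OC)cc(OC)c2c1OC=CC2=O
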